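Late in both earlier runs the electrophile creeps: dawn loses 3.7 percentage points between 25.0 min and 120 min, and winter loses 6.8 points.

| setting | dawn | winter | grey | amber |
|---|---|---|---|---|
| electrophile | 1.1 M | 1.1 M | 1.1 M | 1.1 M |
| nucleophile | 1.1 M | 1.1 M | 1.10 M | 1.10 M |
| free base | 0.67 M | 1.9 M | 1.10 M | 2.20 M |
| remark | run made earlier | run made earlier |  |  |
| time |  |  | 2.0 h | 2.0 h |

| run | time / min | electrophile / % | target / % |
|---|---|---|---|
| dawn | 10.0 | 52.1 | 39.5 |
| dawn | 15.0 | 50.0 | 33.7 |
| dawn | 25.0 | 48.4 | 27.2 |
| dawn | 40.0 | 48.7 | 19.1 |
| dawn | 80.0 | 46.7 | 6.2 |
| dawn | 120 | 44.7 | 4.5 |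
| winter | 10.0 | 52.4 | 38.9 |
| winter | 15.0 | 48.8 | 34.7 |
| winter | 25.0 | 48.5 | 28.7 |
| winter | 40.0 | 48.2 | 18.5 |
| winter | 80.0 | 44.0 | 8.4 |
| winter | 120 | 41.7 | 3.2 |

(readings scatter by 1 percentage point)

- what may be going on: electrophile + nucleophile -> acid set free + target; nucleophile + acid set free <-> protonated nucleophile; acid set free + free base <-> salt of the base; target -> over-reaction product; target <-> isomer of the product

- part of the electrophile that has reacted at the end, grey
- part of the electrophile that has reacted at the end, amber
- what raising the concentration of free base from its lowest to its highest value here does to the part of the electrophile that has reacted (changes below 5 percentage points count as none) (it falls / no change / it rises)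

I read the runs as a ladder of times, slowest first. The creep time, meaning the electrophile left at the last reading over its loss rate after 25.0 min, reads as 19.1 h in dawn and 9.71 h in winter, both longer than the asked 2.0 h. Next, the target's fall in dawn reads as a half-life of 26.2 min, shorter than 2.0 h. Quicker still, dawn's electrophile is down to 50.0% by 15.0 min, inside that half-life and far inside the creep time.

I read the fall and stall this way: during the fall the acid set free goes mostly to nucleophile rather than to free base, so each electrophile reacted costs about two nucleophiles. That gives the stall share S, the part of the electrophile reacted once every nucleophile has either reacted or taken up acid: nucleophile charge over two times electrophile charge, here 50.0%. At 120 min, dawn stands 5.3 points above S and winter 8.3 points, and I expect grey and amber to land about there.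

The forecast gives 56% (53% to 59%) for grey, 59% (55% to 63%) for amber, and no change, judging that free base “scavenges acid poorly or slowly”.

The flask gives 55.5% for grey and 57.5% for amber, a change of 2 points: no change.

    electrophile + nucleophile → acid set free + target (k = 0.00370 M⁻¹ s⁻¹)
    nucleophile + acid set free ⇌ protonated nucleophile, settled at all times (K = 8600 M⁻¹)
    acid set free + free base ⇌ salt of the base (K = 3900 M⁻¹, k = 0.00150 M⁻¹ s⁻¹)
    target → over-reaction product (k = 4.30 × 10⁻⁴ s⁻¹)
    target ⇌ isomer of the product (K = 0.820, k = 3.30 × 10⁻⁵ s⁻¹)

Amber finishes 7.5 points above S, with nucleophile, the limiting reagent, at 0.62% of its charge, and with more acid held as protonated nucleophile, 0.461 M, than as salt of the base, 0.163 M. The 2.0 h is short against that slow passage: after 20.0 h amber reaches 89.7% and grey 81.9%.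

In the neighbour flask, amber with 2.8 M of electrophile, S falls to 19.6%. The computed flask gives 26.0%, which is 6.4 points above it.

(All runs were computed for an exercise; scatter was added.)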